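The numbers of this flask were set for the occasion; the result is computed.

Time is the question here: where does a closed flask of substrate stand after 8.0 min, on a cycle of substrate, target and isomer of the product with an exit to the over-reaction product?

    isomer of the product ⇌ substrate (k1 = 0.0070 /s)
    substrate ⇌ target (K2 = 0.85, k2 = 0.0054 /s)
    target → over-reaction product (k3 = 0.0027 /s)
    target ⇌ isomer of the product (K4 = 1.0, k4 = 0.0050 /s)

substrate 0.050 M; time 8.0 min

* which holds at 8.0 min: what has brought the reaction to rest, or that it has not come to rest (all of the substrate has reacted / it is still moving / forward and back rates have come level)
* share of the substrate used up at 8.0 min
* target at 8.0 min, in percent of the substrate charged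

- the reaction counts as stopped when no species that holds the substrate changes by six tenths of a point or more over the second half of the time
- run time (flask): 8.0 min

My reckoning runs in powers of ten. Step 1 relaxes with a half-life of 0.892 min, much shorter than the run, so I treat substrate, target and isomer as one pool in rapid pre-equilibrium, with c_substrate : c_target : c_isomer = 1 : 0.85 : 0.850. Target is then 31.5% of the pool, and the pool leaks through step 3 at k3 times that share, 0.0510 /min. My quantity is the decade time of the pool, the time in which it falls by one power of ten, 2.3 over that leak: 45.1 min. The run lasts 0.177 of a decade, shorter than the decade time, so the flask is still moving with 66.5% of the pool left. That leaves conversion at 75.4% and target at 20.9%.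

The forecast divides the same kind of pool differently, as 2 : 1 : 0.45, with the step from isomer to substrate “having no reverse term”. It says it is still moving, with conversion 57.7% and target 20.6%. We agree on target and part by 18 percentage points on conversion.

The simulation says it is still moving, with conversion 72.0% and target 20.4%. My conversion lies nearer, 3.4 points above, while the forecast's lies 14 points below. Over the second half of the time the shares in the flask moved by up to 14 points. Carried to 80.0 min, the decade time gives 1.77 decades and substrate 0.623%, against 1.05% in the flask.

For the flask left until 15 min, the decade time gives 0.333 decades, conversion 82.8% and target 14.6%. That flask computes to conversion 79.7% and target 14.8%.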